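1. The ratio of target in the cedar run to target in the elm run barely moved, 1.54 at 1.6 min and 1.54 at 8.2 min, so I replaced each curve by its mean rate, the target reading at 8.2 min divided by that time.

| flask | starting material | reagent | time |
|---|---|---|---|
| elm | 0.100 M | 0.200 M |  |
| oak | 0.0400 M | 0.140 M |  |
| birch | 0.100 M | 0.100 M |  |
| cedar | 0.200 M | 0.200 M |  |
| ash | 0.200 M | 0.400 M | 8.2 min |

| run | time / min | [target] / M |
|---|---|---|
| elm run | 1.6 | 0.0134 |
| elm run | 3.3 | 0.0312 |
| elm run | 4.9 | 0.0416 |
| elm run | 6.6 | 0.0488 |
| elm run | 8.2 | 0.0524 |
| oak run | 1.6 | 0.0053 |
| oak run | 3.3 | 0.0134 |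
| oak run | 4.9 | 0.0181 |
| oak run | 6.6 | 0.0218 |
| oak run | 8.2 | 0.0229 |
| birch run | 1.6 | 0.0079 |
| birch run | 3.3 | 0.0214 |
| birch run | 4.9 | 0.0305 |
| birch run | 6.6 | 0.0367 |
| birch run | 8.2 | 0.0398 |
| cedar run | 1.6 | 0.0207 |
| cedar run | 3.3 | 0.0478 |
| cedar run | 4.9 | 0.0648 |
| cedar run | 6.6 | 0.0754 |
| cedar run | 8.2 | 0.0805 |

(scatter of a reading: 3 × 10⁻⁴ M)

- Overall: starting material + reagent -> target.
- Constant volume, constant temperature.
- The analysis sees a species whether free or bound.
- "The second partner" is reagent.
- An order is taken over about fifteen percent of the charge, up and down.

1. apparent order in [reagent] of the starting rate, round the charge of the elm run (the rate where two percent of its starting material have turned into target)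
2. apparent order in [starting material] of the starting rate, round the charge of the elm run (the rate where two percent of its starting material have turned into target) (one fixed amount of target, the same in the runs compared)
3. target in the ash run at 8.2 min, as a share of the starting material charged

2. I turned the ash question round and asked what ash would need to match the elm share of 52.4%. Ash charges twice the starting material and twice the reagent of elm, and starting material is the limiting reagent in ash, so the shares match if doubling both charges doubles the mean rate.

3. From mean rates I read the order in starting material, m_S = 0.619 (cedar over elm), and the order in reagent, m_R = 0.397 (elm over birch). Their sum, the whole-charge order M = 1.02, has to equal 1 for equal shares, provided these orders hold at the ash charge.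

4. M stood 0.0200 from that line, while the scatter of the birch reading moves it by 0.0109, so my reckoning for ash, 53.0%, lay close to the elm share.

5. The mean has a cost: elm over birch fell from 1.70 at 1.6 min to 1.32 at 8.2 min, so m_R describes the late curve and I did not offer it as a starting order.

6. The forecast gave 0.65 (0.5 to 0.85) for the reagent order, 0.42 (0.3 to 0.6) for the starting-material order and 49% (44% to 54%) for ash, noting “cedar/elm stays at 1.54 throughout”. Its ash share stood below mine.

    starting material ⇌ intermediate + by-product (0.3426 min⁻¹, 4.320 M⁻¹ min⁻¹)
    intermediate + reagent → target (5.076 M⁻¹ min⁻¹)
    2 starting material ⇌ idle substrate dimer, settled at all times (6.680 M⁻¹)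
    target → decomposed product (0.06960 min⁻¹)

The ash run gave 49.7%, less than my 53.0% and inside the forecast's range. The apparent orders of the starting rate, round the elm charge, came out at 0.45 in reagent, below the forecast's low end, and 0.44 in starting material. Measured against elm, ash has a whole-charge order of 0.924, less than M. Carried to the oak run, m_S and m_R gave 0.0258 M at 8.2 min, more than the oak reading there, which was 0.0229 M.

(All runs are simulated with made-up constants; noise was put on by code.)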